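**Retrosynthetic overview**

1. Feature used: in the pyranone ring (O1–C2–C3–C4–C4a–C8a), O1 is bonded to C8a, the arene carbon ortho to the C4 ketone. A fluoride on C8a can therefore be displaced by the C2 oxygen (SNAr) without breaking the C2–O bond.
2. Target ⇐ (MOM removal) 7-O-MOM flavanone ⇐ (O1–C8a SNAr, the only ring-forming step; rings A and B come intact from the starting materials) (S)-β-hydroxy ketone carrying a 2-fluoroaryl ketone.
3. (S)-β-Hydroxy ketone ⇐ (SmI2 cleavage of Cα–O) trans-(2S,3R)-epoxy ketone ⇐ (polyleucine-mediated epoxidation, sets the future C2) E-chalcone ⇐ (Claisen–Schmidt) diprenylated fluoroacetophenone + veratraldehyde.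
4. Diprenylated fluoroacetophenone ⇐ (double Stille prenylation) diiodo MOM ether ⇐ (MOM protection, ortho,ortho-diiodination) 2'-fluoro-4'-hydroxyacetophenone.

Key step: step 7

Assumption: the chalcone of step 4 is taken to follow the facial preference established for the parent chalcone in polyleucine-mediated epoxidation (poly-L-leucine gives the 2R,3S epoxide), so poly-D-leucine is specified; the prenylstannane is a catalogue reagent.

**Route**

Step 1
Reactants: 1 2'-fluoro-4'-hydroxyacetophenone
Product: 2 1-(2-fluoro-4-hydroxy-3,5-diiodophenyl)ethanone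
Conditions: NIS (2.2 equiv), TsOH·H2O (cat.), MeCN, 0 °C to rt
Reagents that add atoms: N-iodosuccinimide, O=C1CCC(=O)N1I
Why: Electrophilic aromatic iodination; the phenol activates only its two free ortho positions (C3 and C5, the para position being blocked by the acetyl group), and both are also meta to the acetyl group, so both should be iodinated.

Step 2
Reactants: 2 1-(2-fluoro-4-hydroxy-3,5-diiodophenyl)ethanone
Product: 3 1-[2-fluoro-3,5-diiodo-4-(methoxymethoxy)phenyl]ethanone
Conditions: MOMCl, i-Pr2NEt, CH2Cl2, 0 °C to rt
Reagents that add atoms: chloromethyl methyl ether, COCCl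
Why: O-alkylation of the acidic diiodophenol with MOMCl (Williamson-type etherification); the phenol must be masked because a free para-phenoxide would cancel the activation of the C–F bond by the ketone in step 7.

Step 3
Reactants: 3 1-[2-fluoro-3,5-diiodo-4-(methoxymethoxy)phenyl]ethanone; 4 tributyl(3-methylbut-2-en-1-yl)stannane
Product: 5 1-[2-fluoro-4-(methoxymethoxy)-3,5-bis(3-methylbut-2-en-1-yl)phenyl]ethanone
Conditions: 4 (2.5 equiv), Pd(PPh3)4 (10 mol%), degassed amine-free DMF, 90 °C
Reagents that add atoms: none
Why: Two-fold Stille coupling: oxidative addition of Pd(0) into each C–I bond, transfer of the prenyl group from tin and reductive elimination at the less hindered CH2 terminus should give the linear 3-methylbut-2-enyl group at C3 and C5, and the neutral conditions leave the ketone, the MOM ether and the C–F bond alone.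

Step 4
Reactants: 5 1-[2-fluoro-4-(methoxymethoxy)-3,5-bis(3-methylbut-2-en-1-yl)phenyl]ethanone; 6 3,4-dimethoxybenzaldehyde
Product: 7 (E)-3-(3,4-dimethoxyphenyl)-1-[2-fluoro-4-(methoxymethoxy)-3,5-bis(3-methylbut-2-en-1-yl)phenyl]prop-2-en-1-one
Conditions: KOH (aq.), EtOH, 0 °C to rt
Reagents that add atoms: none
Why: Claisen–Schmidt condensation: the methyl ketone enolate adds to the non-enolisable aldehyde and E1cB loss of water gives the conjugated enone, whose E geometry is the thermodynamic outcome, while room temperature is chosen to keep hydroxide or ethoxide from attacking the C–F carbon.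

Step 5
Reactants: 7 (E)-3-(3,4-dimethoxyphenyl)-1-[2-fluoro-4-(methoxymethoxy)-3,5-bis(3-methylbut-2-en-1-yl)phenyl]prop-2-en-1-one
Product: 8 [(2S,3R)-3-(3,4-dimethoxyphenyl)oxiran-2-yl][2-fluoro-4-(methoxymethoxy)-3,5-bis(3-methylbut-2-en-1-yl)phenyl]methanone
Conditions: poly-D-leucine (cat.), urea–H2O2, DBU, THF, rt
Reagents that add atoms: hydrogen peroxide (used as its urea adduct), OO
Why: Juliá–Colonna epoxidation (a Weitz–Scheffer nucleophilic epoxidation run on a helical polyleucine): hydroperoxide adds to Cβ of the enone on the face selected by poly-D-leucine, the mirror image of the poly-L-leucine case that gives 2R,3S epoxides, and closure with loss of hydroxide should give the trans-(2S,3R) epoxide, which fixes the oxygen-bearing carbon that becomes C2, while the electron-rich prenyl alkenes are inert to the nucleophilic oxidant.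

Step 6
Reactants: 8 [(2S,3R)-3-(3,4-dimethoxyphenyl)oxiran-2-yl][2-fluoro-4-(methoxymethoxy)-3,5-bis(3-methylbut-2-en-1-yl)phenyl]methanone
Product: 9 (3S)-3-(3,4-dimethoxyphenyl)-1-[2-fluoro-4-(methoxymethoxy)-3,5-bis(3-methylbut-2-en-1-yl)phenyl]-3-hydroxypropan-1-one
Conditions: SmI2 (2.2 equiv), THF/MeOH, −90 °C
Reagents that add atoms: none
Why: Samarium diiodide reduction of an α,β-epoxy ketone: electron transfer to the aryl ketone gives a ketyl that opens the Cα–O bond, a second electron gives the samarium enolate that methanol protonates, and since the Cβ–O bond is not touched the 3R epoxide carbon becomes the 3S carbinol (the descriptor changes only because Cα loses its oxygen).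

Step 7
Reactants: 9 (3S)-3-(3,4-dimethoxyphenyl)-1-[2-fluoro-4-(methoxymethoxy)-3,5-bis(3-methylbut-2-en-1-yl)phenyl]-3-hydroxypropan-1-one
Product: 11 (2S)-2-(3,4-dimethoxyphenyl)-7-(methoxymethoxy)-6,8-bis(3-methylbut-2-en-1-yl)-2,3-dihydro-4H-chromen-4-one, via potassium alkoxide 10 (not isolated)
Conditions: KHMDS (1.0 equiv), THF, −78 °C to 0 °C; quench with pH 7 phosphate buffer
Reagents that add atoms: none
Why: KHMDS removes the C2–OH proton to give potassium alkoxide 10, whose oxygen adds to the fluorine-bearing C8a (ortho to the C4 ketone) to form a Meisenheimer adduct with the charge delocalised through C4a onto the ketone oxygen, and loss of fluoride restores the arene and completes the O1–C8a bond. The closest known reaction type is the intramolecular SNAr etherification of 2-fluoroaryl ketones by tethered alkoxides, which gives chroman-4-ones. The pyranone ring (O1–C2–C3–C4–C4a–C8a) closes in a six-membered addition–elimination at an sp2 carbon, with the breaking C–F bond outside the new ring. No stereocentre is created: C2 keeps the S configuration set in step 5 because its C–O bond is never broken. The step needs ring closure to outrun retro-aldol cleavage and E1cB dehydration of 10 and must leave no base that could open the flavanone; the preferred conformation of a 2-fluoroaryl ketone (C=O turned away from F) holds the side chain and its alkoxide next to C8a, the C7 OMOM group is meta to C8a and is expected to be twisted out of conjugation by its two prenyl neighbours so that the ketone activation is kept, and the single equivalent of non-nucleophilic amide base is consumed as KF.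

Step 8
Reactants: 11 (2S)-2-(3,4-dimethoxyphenyl)-7-(methoxymethoxy)-6,8-bis(3-methylbut-2-en-1-yl)-2,3-dihydro-4H-chromen-4-one
Product: 12 (2S)-2-(3,4-dimethoxyphenyl)-7-hydroxy-6,8-bis(3-methylbut-2-en-1-yl)-2,3-dihydro-4H-chromen-4-one (IN0946)
Conditions: HCl (1.25 M in MeOH), 0 °C to rt, short reaction time; NaHCO3 work-up kept brief
Reagents that add atoms: none
Why: Acid-catalysed acetal methanolysis: protonation of the MOM ether and trapping of the methoxymethyl cation by methanol frees the C7 phenol, and low temperature with a short reaction time is meant to keep the acid from adding the phenol across an ortho prenyl double bond, while C2 is not involved.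

**Compound list**

1 | 2'-fluoro-4'-hydroxyacetophenone | CC(=O)c1ccc(O)cc1F | starting material
2 | 1-(2-fluoro-4-hydroxy-3,5-diiodophenyl)ethanone | CC(=O)c1cc(I)c(O)c(I)c1F | intermediate
3 | 1-[2-fluoro-3,5-diiodo-4-(methoxymethoxy)phenyl]ethanone | CC(=O)c1cc(I)c(OCOC)c(I)c1F | intermediate
4 | tributyl(3-methylbut-2-en-1-yl)stannane | CCCC[Sn](CCCC)(CCCC)CC=C(C)C | starting material
5 | 1-[2-fluoro-4-(methoxymethoxy)-3,5-bis(3-methylbut-2-en-1-yl)phenyl]ethanone | CC(=O)c1cc(CC=C(C)C)c(OCOC)c(CC=C(C)C)c1F | intermediate
6 | 3,4-dimethoxybenzaldehyde | COc1ccc(C=O)cc1OC | starting material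
7 | (E)-3-(3,4-dimethoxyphenyl)-1-[2-fluoro-4-(methoxymethoxy)-3,5-bis(3-methylbut-2-en-1-yl)phenyl]prop-2-en-1-one | COc1ccc(/C=C/C(=O)c2cc(CC=C(C)C)c(OCOC)c(CC=C(C)C)c2F)cc1OC | intermediate
8 | [(2S,3R)-3-(3,4-dimethoxyphenyl)oxiran-2-yl][2-fluoro-4-(methoxymethoxy)-3,5-bis(3-methylbut-2-en-1-yl)phenyl]methanone | COc1ccc([C@H]2O[C@@H]2C(=O)c2cc(CC=C(C)C)c(OCOC)c(CC=C(C)C)c2F)cc1OC | intermediate
9 | (3S)-3-(3,4-dimethoxyphenyl)-1-[2-fluoro-4-(methoxymethoxy)-3,5-bis(3-methylbut-2-en-1-yl)phenyl]-3-hydroxypropan-1-one | COc1ccc([C@@H](O)CC(=O)c2cc(CC=C(C)C)c(OCOC)c(CC=C(C)C)c2F)cc1OC | intermediate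
10 | potassium (1S)-1-(3,4-dimethoxyphenyl)-3-[2-fluoro-4-(methoxymethoxy)-3,5-bis(3-methylbut-2-en-1-yl)phenyl]-3-oxopropan-1-olate | COc1ccc([C@@H]([O-])CC(=O)c2cc(CC=C(C)C)c(OCOC)c(CC=C(C)C)c2F)cc1OC.[K+] | intermediate
11 | (2S)-2-(3,4-dimethoxyphenyl)-7-(methoxymethoxy)-6,8-bis(3-methylbut-2-en-1-yl)-2,3-dihydro-4H-chromen-4-one | COc1ccc([C@@H]2CC(=O)c3cc(CC=C(C)C)c(OCOC)c(CC=C(C)C)c3O2)cc1OC | intermediate
12 | (2S)-2-(3,4-dimethoxyphenyl)-7-hydroxy-6,8-bis(3-methylbut-2-en-1-yl)-2,3-dihydro-4H-chromen-4-one (IN0946) | COc1ccc([C@@H]2CC(=O)c3cc(CC=C(C)C)c(O)c(CC=C(C)C)c3O2)cc1OC | target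

**Step count and risks**

Total step count: 8. Longest linear sequence: 8 steps (1 to 12).

Steps most likely to fail:

1. Step 7 (key step). The alkoxide may break down by retro-aldol cleavage, or pass its charge to C3 and lose hydroxide, faster than it closes on C8a; base left in solution may also reopen the flavanone through its enolate and scramble C2. Fallback (ring closure by oxa-Michael addition, enantiomer obtained by resolution): it sets out from chalcone 7 and returns at 11. Fluoride is exchanged for oxygen by SNAr with the sodium alkoxide of 2-(methylsulfonyl)ethanol (NaH, DMF, 0 °C to rt). The resulting 2'-[2-(methylsulfonyl)ethoxy]chalcone F1 (not isolated) loses methyl vinyl sulfone by β-elimination in the same flask to give the 2'-hydroxychalcone F2. NaOAc in refluxing EtOH then closes the ring by the classical intramolecular oxa-Michael addition to give the racemic 7-O-MOM flavanone F3. Preparative chromatography on a chiral stationary phase delivers the 2S enantiomer 11.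

2. Step 3. The prenyl group may be transferred through its tertiary end (1,1-dimethylallyl product), the second coupling at the flanked C3–I may stall, or the iodide may be lost by protodeiodination. Fallback (allylation, then olefin metathesis): it sets out from 3 and returns at 5. Two-fold Stille coupling with allyltributylstannane (Pd(PPh3)4, DMF, 90 °C), where an unsubstituted allyl group raises no regiochemical question, gives the 3,5-diallyl ketone F4. Cross-metathesis with excess 2-methyl-2-butene under a second-generation ruthenium carbene catalyst (CH2Cl2, 40 °C) converts both allyl groups into prenyl groups and gives 5.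

3. Step 5. Hydroperoxide addition to an enone deactivated by the electron-rich dimethoxyphenyl ring may be slow, facial discrimination by the polypeptide may be weak for the ortho-fluoro aryl ketone, and hydroperoxide may attack the C–F carbon. Fallback (direct catalytic enantioselective aldol, bypassing steps 4 to 6): it sets out from ketone 5 (with aldehyde 6) and returns at 9. TMSOTf and Et3N in CH2Cl2 at 0 °C give the trimethylsilyl enol ether F5. A Lewis-base-catalysed enantioselective Mukaiyama aldol addition to 6 (SiCl4, chiral bisphosphoramide, i-Pr2NEt, CH2Cl2, −78 °C), using the catalyst antipode that directs the enol ether to the Si face of the aldehyde, should give 9 after aqueous work-up.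

**Further compounds**

F1 | step 7 | (E)-3-(3,4-dimethoxyphenyl)-1-[4-(methoxymethoxy)-3,5-bis(3-methylbut-2-en-1-yl)-2-[2-(methylsulfonyl)ethoxy]phenyl]prop-2-en-1-one | COc1ccc(/C=C/C(=O)c2cc(CC=C(C)C)c(OCOC)c(CC=C(C)C)c2OCCS(C)(=O)=O)cc1OC
F2 | step 7 | (E)-3-(3,4-dimethoxyphenyl)-1-[2-hydroxy-4-(methoxymethoxy)-3,5-bis(3-methylbut-2-en-1-yl)phenyl]prop-2-en-1-one | COc1ccc(/C=C/C(=O)c2cc(CC=C(C)C)c(OCOC)c(CC=C(C)C)c2O)cc1OC
F3 | step 7 | racemic 2-(3,4-dimethoxyphenyl)-7-(methoxymethoxy)-6,8-bis(3-methylbut-2-en-1-yl)-2,3-dihydro-4H-chromen-4-one | COc1ccc(C2CC(=O)c3cc(CC=C(C)C)c(OCOC)c(CC=C(C)C)c3O2)cc1OC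
F4 | step 3 | 1-[2-fluoro-4-(methoxymethoxy)-3,5-di(prop-2-en-1-yl)phenyl]ethanone | CC(=O)c1cc(CC=C)c(OCOC)c(CC=C)c1F
F5 | step 5 | ({1-[2-fluoro-4-(methoxymethoxy)-3,5-bis(3-methylbut-2-en-1-yl)phenyl]ethenyl}oxy)trimethylsilane | C=C(O[Si](C)(C)C)c1cc(CC=C(C)C)c(OCOC)c(CC=C(C)C)c1F
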